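The violet run's first readings already show less left-handed substrate left than right-handed substrate.

| flask | left-handed substrate | right-handed substrate | reagent | free catalyst | remark | time |
|---|---|---|---|---|---|---|
| violet | 5.0 × 10⁻⁴ M | 5.0 × 10⁻⁴ M | 1.5 mM | 0.70 µM | run made earlier |  |
| grey | 5.0 × 10⁻⁴ M | 5.0 × 10⁻⁴ M | 1.5 mM | 1.1 µM | run made earlier |  |
| ochre | 7.5 × 10⁻⁴ M | 7.5 × 10⁻⁴ M | 1.5 mM | 0.50 µM | run made earlier |  |
| flask | 5.0 × 10⁻⁴ M | 5.0 × 10⁻⁴ M | 1.50 mM | 0.50 µM |  | 4.0 min |

| run | time / min | right-handed substrate / % | left-handed substrate / % |
|---|---|---|---|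
| violet | 0.250 | 33 | 9 |
| violet | 0.833 | 24 | 2 |
| violet | 1.33 | 22 | 3 |
| violet | 2.50 | 10 | 0 |
| violet | 3.00 | 9 | 0 |
| grey | 0.250 | 29 | 5 |
| grey | 0.833 | 16 | 1 |
| grey | 1.33 | 12 | 0 |
| grey | 2.50 | 5 | 0 |
| grey | 3.00 | 5 | 2 |
| ochre | 0.250 | 43 | 23 |
| ochre | 0.833 | 31 | 10 |
| ochre | 1.33 | 30 | 4 |
| ochre | 2.50 | 26 | 0 |
| ochre | 3.00 | 22 | 1 |

(standard deviation of a reading: 1.5 percentage points)

- free catalyst is single-handed; left-handed substrate and right-handed substrate are mirror images of each other, charged as a racemate, each of them at the stated concentration

- whether the excess of right-handed substrate over left-handed substrate among what is left of the two reaches 95 % by 4.0 min (yes / no)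
- the highest excess of right-handed substrate over left-handed substrate among what is left of the two up to 4.0 min

I count half-lives, measuring each substrate against its own half of the charge. I assume both share one clock, however that clock slows. Pooling the first readings of violet and grey gives 4.18, a reading that carries their scatter. This is the selectivity factor: the half-lives the left-handed substrate passes for each half-life of the right-handed substrate.

Now I draw the excess against right-handed half-lives. It starts at zero and climbs about 110 points per half-life. It reaches 0.5, as a fraction, after 0.498 half-lives, then bends towards its ceiling of 100 %. It reaches 95 % after 1.66 half-lives, with 15.8 % of the total charge left as right-handed substrate.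

Does the flask get there? I scale the half-lives counted at 3.00 min by catalyst charge. Violet gives 1.77 and grey gives 1.51, on either side of 1.66, so I put the crossing near that time. Violet's count means 96.0 %, and the last minute adds to it, so I say yes, with a top above 95 %.

The forecast says yes, with a top of 99.6 % (range 97.5 % to 100 %), the excess “still rising at 4 min”.

The flask gives yes and 97.7 %.

    reagent + free catalyst → spent catalyst (k = 24.0 M⁻¹ s⁻¹)
    reagent + catalyst intermediate A → free catalyst + left-handed product (k = 1.50 × 10⁵ M⁻¹ s⁻¹)
    free catalyst + right-handed substrate ⇌ catalyst intermediate B (K = 1900 M⁻¹, k = 9.80 × 10⁶ M⁻¹ s⁻¹)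
    free catalyst + left-handed substrate ⇌ catalyst intermediate A (K = 3000 M⁻¹, k = 4.30 × 10⁷ M⁻¹ s⁻¹)
    reagent + catalyst intermediate B → free catalyst + right-handed product (k = 55000 M⁻¹ s⁻¹)
    free catalyst ⇌ dormant form (K = 3.00, k = 0.140 s⁻¹)

In the flask, the left-handed substrate falls to 11.3 % of the total charge by 0.400 min, passing through catalyst intermediate A into left-handed product. The right-handed substrate then goes on through catalyst intermediate B while spent catalyst climbs from 16.1 % to 62.6 % of the catalyst charged by 4.00 min. The excess reaches 95 % at 2.73 min, with 16.5 % right-handed substrate left, against my 15.8 %. The flask's amounts at 4.00 min give a factor of 4.31. On the ochre run, the first left-handed reading of 23 % and my factor give 41.5 % right-handed substrate, and the reading is 43 %.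

The data are calculated with made-up constants, and the scatter is random.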